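**Retrosynthetic overview**
1. C12–C13 is made last, by nickel-catalysed cross-electrophile coupling of the unprotected triol iodide 25 with 3-bromofuran-2(5H)-one 29; the butenolide ring is brought in preformed, from furfural.
2. The 7-OH comes from allylic oxidation of the 8(17)-alkene to the 7-ketone and axial hydride delivery; 3-OH and 19-OH come from reduction of a bicyclic β-keto ester, which also releases a recoverable 8-phenylmenthyl auxiliary.
3. Rings A and B form in one oxidative radical cascade on the acyclic (E,E)-dienyl β-keto ester 19: ring A first (C4–C5), then ring B (C10–C9), with the exocyclic C8=C17 alkene formed at termination.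
4. C5–C6 is made by palladium-catalysed Negishi coupling of alkylzinc 18 with alkenyl iodide 17; both E-trisubstituted alkenes come from zirconium-catalysed methylalumination of but-3-yn-1-ol and prop-2-yn-1-ol.
5. Three branches converge: 8 (C6–C12, C17), 17 (C1–C5, C18–C20 plus auxiliary) and 29 (C13–C16).

Assumption: the (1S,2R,5S)-(+)-enantiomer of 8-phenylmenthol is taken as the auxiliary that leaves open the radical face leading to the 4S,5S,9R,10S series of 20; if the sense of induction proved opposite, the (1R,2S,5R)-(−)-enantiomer would be used in step 6 and nothing else would change.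

Conventions: labdane numbering is used for the skeleton (decalin C1–C10; C4 carries methyl C18 and C19; C10 carries methyl C20; C8 carries C17; C9 carries C11–C12; butenolide C13–C16). "8-Phenylmenthyl" means (1S,2R,5S)-5-methyl-2-(2-phenylpropan-2-yl)cyclohexyl.

**Branch 1: C6–C12 unit**

Step 1
Reactants: 1 but-3-yn-1-ol
Product: 2 tert-butyl(but-3-yn-1-yloxy)dimethylsilane
Conditions: TBSCl, imidazole, DMF, 0 °C to rt
Reagents that add atoms: tert-butyldimethylsilyl chloride, C[Si](C)(Cl)C(C)(C)C
Why: Standard silyl ether formation; the TBS group keeps the C6 oxygen apart from the C12 oxygen introduced next.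

Step 2
Reactants: 2 tert-butyl(but-3-yn-1-yloxy)dimethylsilane; 3 oxirane
Product: 6 (E)-6-[(tert-butyldimethylsilyl)oxy]-4-methylhex-3-en-1-ol, via alkenylalane 4 (not isolated), via lithium alkenylaluminate 5 (not isolated)
Conditions: AlMe3 (2.0 equiv), Cp2ZrCl2 (0.25 equiv), CH2Cl2, 0 °C to rt; evaporate; n-BuLi (1.0 equiv), hexane/THF, −78 °C; 3 (3 equiv), −78 to 0 °C; aq. sodium potassium tartrate
Reagents that add atoms: trimethylaluminium, C[Al](C)C
Why: Negishi zirconium-catalysed methylalumination adds CH3 and Al syn across the alkyne with CH3 on the internal carbon, and the butyl ate complex opens oxirane with retention at the alkenyl carbon, which fixes the E geometry of C8=C9 (C7 trans to C11).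

Step 3
Reactants: 6 (E)-6-[(tert-butyldimethylsilyl)oxy]-4-methylhex-3-en-1-ol
Product: 7 tert-butyl{[(E)-6-chloro-3-methylhex-3-en-1-yl]oxy}dimethylsilane
Conditions: N-chlorosuccinimide, PPh3, CH2Cl2, 0 °C to rt
Reagents that add atoms: N-chlorosuccinimide, O=C1CCC(=O)N1Cl
Why: Appel-type chlorination, SN2 displacement of the primary alkoxyphosphonium by chloride; silyl ether and alkene are untouched.

Step 4
Reactants: 7 tert-butyl{[(E)-6-chloro-3-methylhex-3-en-1-yl]oxy}dimethylsilane
Product: 8 (E)-1-bromo-6-chloro-3-methylhex-3-ene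
Conditions: Ph3PBr2, CH2Cl2, rt; aq. NaHCO3
Reagents that add atoms: dibromotriphenylphosphorane, BrP(Br)(c1ccccc1)(c1ccccc1)c1ccccc1
Why: Direct conversion of a primary silyl ether into the bromide (silyl transfer to bromide, then SN2 on the alkoxyphosphonium), giving a C–Br/C–Cl pair of clearly different reactivity.

**Branch 2: C1–C5 unit with the β-keto ester and auxiliary**

Step 5
Reactants: 9 methyl 3-oxobutanoate
Product: 10 methyl 2-methyl-3-oxobutanoate (racemic)
Conditions: MeI, K2CO3, acetone, reflux
Reagents that add atoms: iodomethane, CI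
Why: C-Methylation of the β-keto ester enolate (SN2) installs C18.

Step 6
Reactants: 10 methyl 2-methyl-3-oxobutanoate
Product: 11 8-phenylmenthyl 2-methyl-3-oxobutanoate (epimers at the α-carbon)
Conditions: (1S,2R,5S)-(+)-8-phenylmenthol (1.0 equiv), DMAP (0.2 equiv), toluene, reflux, MeOH distilled off
Reagents that add atoms: (1S,2R,5S)-8-phenylmenthol, O[C@H]1C[C@@H](C)CC[C@@H]1C(C)(C)c1ccccc1
Why: DMAP-catalysed transesterification of a β-keto ester through its acylketene attaches the recoverable chiral auxiliary that will control the facial sense of the radical cyclization.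

Step 7
Reactants: 12 prop-2-yn-1-ol
Product: 14 (E)-3-iodo-2-methylprop-2-en-1-ol, via alkenylalane 13 (not isolated)
Conditions: AlMe3 (3.0 equiv), Cp2ZrCl2 (0.25 equiv), CH2Cl2, 0 °C to rt; then I2, THF, −30 to 0 °C; aq. NaHCO3/Na2S2O3
Reagents that add atoms: trimethylaluminium, C[Al](C)C; iodine, II
Why: Negishi zirconium-catalysed methylalumination (syn addition, CH3 on the internal carbon) followed by iodinolysis of the C–Al bond with retention gives the E alkenyl iodide.

Step 8
Reactants: 14 (E)-3-iodo-2-methylprop-2-en-1-ol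
Product: 15 (E)-3-bromo-1-iodo-2-methylprop-1-ene
Conditions: CBr4, PPh3, CH2Cl2, 0 °C
Reagents that add atoms: tetrabromomethane, BrC(Br)(Br)Br
Why: Appel bromination of the primary allylic alcohol by SN2 on the alkoxyphosphonium, with the alkene geometry retained.

Step 9
Reactants: 11 8-phenylmenthyl 2-methyl-3-oxobutanoate; 15 (E)-3-bromo-1-iodo-2-methylprop-1-ene
Product: 17 8-phenylmenthyl (E)-7-iodo-2,6-dimethyl-3-oxohept-6-enoate, via dienolate dianion 16 (not isolated)
Conditions: NaH (1.1 equiv), THF, 0 °C; n-BuLi (1.05 equiv), 0 °C; then 15, 0 °C; aq. HCl (1 M) quench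
Reagents that add atoms: none
Why: Weiler dianion alkylation: the more reactive γ-carbanion of the β-keto ester dianion displaces the allylic bromide (SN2) and forms C1–C2, while the alkenyl iodide is inert.

**Fragment union and core**

Step 10
Reactants: 8 (E)-1-bromo-6-chloro-3-methylhex-3-ene; 17 8-phenylmenthyl (E)-7-iodo-2,6-dimethyl-3-oxohept-6-enoate
Product: 19 8-phenylmenthyl (6E,10E)-13-chloro-2,6,10-trimethyl-3-oxotrideca-6,10-dienoate, via alkylzinc bromide 18 (not isolated)
Conditions: 8, Zn dust, LiCl, THF, 50 °C; then 17, Pd(PPh3)4 (5 mol %), THF, rt to 40 °C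
Reagents that add atoms: none
Why: Negishi cross-coupling: zinc inserts into the C–Br bond only (C–Cl inert) and palladium couples the alkylzinc with the alkenyl iodide with retention, forming C5–C6 and keeping C10=C5 E; the alkylzinc halide is too weakly basic to be quenched by the β-keto ester.

Step 11
Reactants: 19 8-phenylmenthyl (6E,10E)-13-chloro-2,6,10-trimethyl-3-oxotrideca-6,10-dienoate
Product: 20 8-phenylmenthyl (4S,5S,9R,10S)-12-chloro-3-oxo-13,14,15,16-tetranorlabd-8(17)-en-19-oate
Conditions: Mn(OAc)3·2H2O (2.2 equiv), Cu(OAc)2·H2O (0.2 equiv), degassed AcOH, 25 °C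
Reagents that add atoms: none
Why: Snider-type oxidative free-radical polyene cyclization: Mn(OAc)3 generates the C4 radical, which closes ring A 6-endo on the E C10=C5 alkene through a chair with the ester carbonyl turned away from the ketone oxygen (ester axial, cis to C20) on the face left open by the phenyl group of the auxiliary (absolute control; the minor diastereomer is removed by chromatography), the C10 radical closes ring B 6-endo on the E C8=C9 alkene (trans-decalin, C11 equatorial), and Cu(OAc)2 oxidises the C8 radical to the exocyclic alkene.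

Step 12
Reactants: 20 8-phenylmenthyl (4S,5S,9R,10S)-12-chloro-3-oxo-13,14,15,16-tetranorlabd-8(17)-en-19-oate
Product: 21 8-phenylmenthyl (4S,5S,7S,9S,10S)-12-chloro-7-hydroxy-3-oxo-13,14,15,16-tetranorlabd-8(17)-en-19-oate (axial 7-OH, with some 7-epimer)
Conditions: SeO2 (0.5 equiv), t-BuOOH (3 equiv), CH2Cl2, rt
Reagents that add atoms: tert-butyl hydroperoxide, CC(C)(C)OO
Why: SeO2/t-BuOOH allylic hydroxylation (ene reaction, then 2,3-sigmatropic shift) attacks the ring CH2 (C7) in preference to the hindered C9 methine and keeps the alkene exocyclic; the C7 configuration is of no consequence because it is erased in step 13.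

Step 13
Reactants: 21 8-phenylmenthyl (4S,5S,7S,9S,10S)-12-chloro-7-hydroxy-3-oxo-13,14,15,16-tetranorlabd-8(17)-en-19-oate
Product: 22 8-phenylmenthyl (4S,5S,9S,10S)-12-chloro-3,7-dioxo-13,14,15,16-tetranorlabd-8(17)-en-19-oate
Conditions: Dess–Martin periodinane, CH2Cl2, 0 °C to rt
Reagents that add atoms: none
Why: Dess–Martin oxidation of the only free (allylic) alcohol gives the exo-methylene ketone under mild conditions that do not move the double bond into the ring.

Step 14
Reactants: 22 8-phenylmenthyl (4S,5S,9S,10S)-12-chloro-3,7-dioxo-13,14,15,16-tetranorlabd-8(17)-en-19-oate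
Product: 23 8-phenylmenthyl (3R,4S,5S,7R,9S,10S)-12-chloro-3,7-dihydroxy-13,14,15,16-tetranorlabd-8(17)-en-19-oate
Conditions: NaBH4, CeCl3·7H2O, MeOH, −78 to 0 °C
Reagents that add atoms: none
Why: Luche reduction: 1,2-selective hydride delivery to the enone and to the C3 ketone along the axial trajectory on the face opposite the axial C20 and C19 groups (equatorial approach at C3 is blocked by the C4 substituents and at C7 is torsionally disfavoured), so both new alcohols are equatorial (3R, 7R).

Step 15
Reactants: 23 8-phenylmenthyl (3R,4S,5S,7R,9S,10S)-12-chloro-3,7-dihydroxy-13,14,15,16-tetranorlabd-8(17)-en-19-oate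
Product: 24 (3R,4R,5S,7R,9S,10S)-12-chloro-13,14,15,16-tetranorlabd-8(17)-ene-3,7,19-triol
Conditions: i-Bu2AlH (8 equiv), CH2Cl2, −78 °C to rt; aq. sodium potassium tartrate
Reagents that add atoms: none
Why: Hydride reduction of the hindered ester to the primary alcohol with i-Bu2AlH releases the auxiliary for recovery and leaves the primary alkyl chloride untouched.

Step 16
Reactants: 24 (3R,4R,5S,7R,9S,10S)-12-chloro-13,14,15,16-tetranorlabd-8(17)-ene-3,7,19-triol
Product: 25 (3R,4R,5S,7R,9S,10S)-12-iodo-13,14,15,16-tetranorlabd-8(17)-ene-3,7,19-triol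
Conditions: NaI (10 equiv), acetone, reflux
Reagents that add atoms: sodium iodide, [Na+].[I-]
Why: Finkelstein halide exchange (SN2), driven by precipitation of NaCl, gives the iodide needed for the coupling; the free hydroxyl groups are unaffected.

**Branch 3: butenolide partner**

Step 17
Reactants: 26 furan-2-carbaldehyde (furfural)
Product: 27 furan-2(5H)-one
Conditions: 30% H2O2, HCO2H, CH2Cl2/H2O, reflux; then Et3N (cat.)
Reagents that add atoms: hydrogen peroxide, OO
Why: Baeyer–Villiger oxidation of furfural by performic acid to 2-furyl formate, then hydrolysis and tautomerization of 2-hydroxyfuran, gives the butenolide.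

Step 18
Reactants: 27 furan-2(5H)-one
Product: 29 3-bromofuran-2(5H)-one, via trans-dibromolactone 28 (not isolated)
Conditions: Br2, CH2Cl2, rt; then Et3N, 0 °C
Reagents that add atoms: bromine, BrBr
Why: Anti addition of bromine to the alkene followed by E1cB-type loss of HBr (acidic α-hydrogen, β-bromide) leaves bromine on the α-carbon.

**Final coupling**

Step 19
Reactants: 25 (3R,4R,5S,7R,9S,10S)-12-iodo-13,14,15,16-tetranorlabd-8(17)-ene-3,7,19-triol; 29 3-bromofuran-2(5H)-one
Product: 30 (3R,4R,5S,7R,9S,10S)-3,7,19-trihydroxylabda-8(17),13-dien-16,15-olide (target)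
Conditions: NiBr2·MeOCH2CH2OMe (10 mol %), 4,4′-di-tert-butyl-2,2′-bipyridine (12 mol %), Zn dust (2 equiv), DMA, 25 °C, 29 (1.5 equiv) added over 3 h
Reagents that add atoms: none
Why: Proposed new method: nickel-catalysed reductive cross-electrophile coupling of an unactivated primary alkyl iodide with an α-bromobutenolide in the presence of three free hydroxyl groups, a substrate pairing not yet demonstrated; zerovalent nickel (bipyridine) inserts fastest into the electron-poor C(sp2)–Br bond of 29, the alkyl iodide is converted into the primary C12 radical by halogen abstraction at monovalent nickel, the radical is captured by the alkenylnickel bromide, C12–C13 reductive elimination occurs from trivalent nickel and Zn returns nickel to the low-valent state, and because no basic organometallic accumulates the OH groups and the lactone survive, while slow addition of 29 keeps its concentration low against radical conjugate addition; the closest known reaction type is the nickel-catalysed cross-electrophile coupling of alkyl halides with alkenyl or aryl bromides.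

**Compound list**

1 | but-3-yn-1-ol | C#CCCO | starting material
2 | tert-butyl(but-3-yn-1-yloxy)dimethylsilane | C#CCCO[Si](C)(C)C(C)(C)C | intermediate
3 | oxirane | C1CO1 | starting material
4 | (E)-[4-(tert-butyldimethylsilyloxy)-2-methylbut-1-en-1-yl]dimethylalumane | C[Al](C)/C=C(\C)CCO[Si](C)(C)C(C)(C)C | intermediate
5 | lithium butyl[(E)-4-(tert-butyldimethylsilyloxy)-2-methylbut-1-en-1-yl]dimethylaluminate | [Li+].CCCC[Al-](C)(C)/C=C(\C)CCO[Si](C)(C)C(C)(C)C | intermediate
6 | (E)-6-[(tert-butyldimethylsilyl)oxy]-4-methylhex-3-en-1-ol | OCC/C=C(\C)CCO[Si](C)(C)C(C)(C)C | intermediate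
7 | tert-butyl{[(E)-6-chloro-3-methylhex-3-en-1-yl]oxy}dimethylsilane | ClCC/C=C(\C)CCO[Si](C)(C)C(C)(C)C | intermediate
8 | (E)-1-bromo-6-chloro-3-methylhex-3-ene | ClCC/C=C(\C)CCBr | intermediate
9 | methyl 3-oxobutanoate | COC(=O)CC(C)=O | starting material
10 | methyl 2-methyl-3-oxobutanoate (racemic) | COC(=O)C(C)C(C)=O | intermediate
11 | (1S,2R,5S)-5-methyl-2-(2-phenylpropan-2-yl)cyclohexyl 2-methyl-3-oxobutanoate (α-epimers) | CC(=O)C(C)C(=O)O[C@H]1C[C@@H](C)CC[C@@H]1C(C)(C)c1ccccc1 | intermediate
12 | prop-2-yn-1-ol | C#CCO | starting material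
13 | dimethylaluminium alkoxide of (E)-3-(dimethylalumanyl)-2-methylprop-2-en-1-ol | C[Al](C)/C=C(\C)CO[Al](C)C | intermediate
14 | (E)-3-iodo-2-methylprop-2-en-1-ol | OC/C(C)=C/I | intermediate
15 | (E)-3-bromo-1-iodo-2-methylprop-1-ene | BrC/C(C)=C/I | intermediate
16 | sodium lithium dienediolate (dianion) of 11 | [Na+].[Li+].C=C([O-])C(C)=C([O-])O[C@H]1C[C@@H](C)CC[C@@H]1C(C)(C)c1ccccc1 | intermediate
17 | 8-phenylmenthyl (E)-7-iodo-2,6-dimethyl-3-oxohept-6-enoate (C2 epimers) | I/C=C(\C)CCC(=O)C(C)C(=O)O[C@H]1C[C@@H](C)CC[C@@H]1C(C)(C)c1ccccc1 | intermediate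
18 | [(E)-6-chloro-3-methylhex-3-en-1-yl]zinc bromide | ClCC/C=C(\C)CC[Zn]Br | intermediate
19 | 8-phenylmenthyl (6E,10E)-13-chloro-2,6,10-trimethyl-3-oxotrideca-6,10-dienoate (C2 epimers) | ClCC/C=C(\C)CC/C=C(\C)CCC(=O)C(C)C(=O)O[C@H]1C[C@@H](C)CC[C@@H]1C(C)(C)c1ccccc1 | intermediate
20 | 8-phenylmenthyl (4S,5S,9R,10S)-12-chloro-3-oxo-13,14,15,16-tetranorlabd-8(17)-en-19-oate (trans-decalin, axial ester) | C=C1CC[C@@H]2[C@](C)(C(=O)O[C@H]3C[C@@H](C)CC[C@@H]3C(C)(C)c3ccccc3)C(=O)CC[C@@]2(C)[C@@H]1CCCl | intermediate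
21 | 8-phenylmenthyl (4S,5S,7S,9S,10S)-12-chloro-7-hydroxy-3-oxo-13,14,15,16-tetranorlabd-8(17)-en-19-oate (axial 7-OH) | C=C1[C@@H](O)C[C@@H]2[C@](C)(C(=O)O[C@H]3C[C@@H](C)CC[C@@H]3C(C)(C)c3ccccc3)C(=O)CC[C@@]2(C)[C@@H]1CCCl | intermediate
22 | 8-phenylmenthyl (4S,5S,9S,10S)-12-chloro-3,7-dioxo-13,14,15,16-tetranorlabd-8(17)-en-19-oate | C=C1C(=O)C[C@@H]2[C@](C)(C(=O)O[C@H]3C[C@@H](C)CC[C@@H]3C(C)(C)c3ccccc3)C(=O)CC[C@@]2(C)[C@@H]1CCCl | intermediate
23 | 8-phenylmenthyl (3R,4S,5S,7R,9S,10S)-12-chloro-3,7-dihydroxy-13,14,15,16-tetranorlabd-8(17)-en-19-oate (both OH equatorial) | C=C1[C@H](O)C[C@@H]2[C@](C)(C(=O)O[C@H]3C[C@@H](C)CC[C@@H]3C(C)(C)c3ccccc3)[C@H](O)CC[C@@]2(C)[C@@H]1CCCl | intermediate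
24 | (3R,4R,5S,7R,9S,10S)-12-chloro-13,14,15,16-tetranorlabd-8(17)-ene-3,7,19-triol | C=C1[C@H](O)C[C@@H]2[C@](C)(CO)[C@H](O)CC[C@@]2(C)[C@@H]1CCCl | intermediate
25 | (3R,4R,5S,7R,9S,10S)-12-iodo-13,14,15,16-tetranorlabd-8(17)-ene-3,7,19-triol | C=C1[C@H](O)C[C@@H]2[C@](C)(CO)[C@H](O)CC[C@@]2(C)[C@@H]1CCI | intermediate
26 | furan-2-carbaldehyde | O=Cc1ccco1 | starting material
27 | furan-2(5H)-one | O=C1OCC=C1 | intermediate
28 | trans-3,4-dibromodihydrofuran-2(3H)-one (racemic) | O=C1OC[C@H](Br)[C@H]1Br | intermediate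
29 | 3-bromofuran-2(5H)-one | O=C1OCC=C1Br | intermediate
30 | (3R,4R,5S,7R,9S,10S)-3,7,19-trihydroxylabda-8(17),13-dien-16,15-olide; 3-{2-[(1S,3R,4aS,5R,6R,8aS)-3,6-dihydroxy-5-(hydroxymethyl)-5,8a-dimethyl-2-methylidenedecahydronaphthalen-1-yl]ethyl}furan-2(5H)-one | C=C1[C@H](O)C[C@@H]2[C@](C)(CO)[C@H](O)CC[C@@]2(C)[C@@H]1CCC1=CCOC1=O | target

**Step count and risks**

Total step count: 19. Longest linear sequence: 12 steps (steps 1, 2, 3, 4, 10, 11, 12, 13, 14, 15, 16, 19, from but-3-yn-1-ol).

Three steps most likely to fail: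

Step 10 (Negishi coupling next to an acidic β-keto ester). The alkylzinc may be partly protonated or the coupling may be slow. Fallback: couple first and install the keto ester afterwards. It sets out from 8 (as its zinc reagent 18) and 14 and comes back at 19. Zinc reagent 18 is coupled under the same palladium catalysis with the iodo alcohol 14 itself (free hydroxyl tolerated) to give (2E,6E)-10-chloro-2,6-dimethyldeca-2,6-dien-1-ol F1. CBr4/PPh3 converts this into (2E,6E)-1-bromo-10-chloro-2,6-dimethyldeca-2,6-diene F2. The dianion 16 of 11 is then alkylated with this allylic bromide (chloride inert at 0 °C) to give 19.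

Step 11 (oxidative bicyclization). Risks are moderate yield, endocyclic alkene isomers from the termination, and imperfect auxiliary control. Fallback: a group-transfer radical cascade that needs no oxidant and makes the alkene in a separate step. It sets out from 19 and comes back at 20. Selenenylation of 19 (NaH, PhSeCl, THF) gives 8-phenylmenthyl (6E,10E)-13-chloro-2,6,10-trimethyl-3-oxo-2-(phenylselanyl)trideca-6,10-dienoate F3. Sunlamp irradiation in benzene effects the phenylselanyl group-transfer bicyclization (same radical, same facial control) to the tertiary selenide 8-phenylmenthyl (4S,5S,8S,9S,10R)-12-chloro-3-oxo-8-(phenylselanyl)-13,14,15,16-tetranorlabdan-19-oate F4. H2O2/pyridine then gives the selenoxide, whose syn-elimination toward the freely rotating methyl group returns 20.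

Step 19 (the proposed new coupling). Risks are conjugate addition of the C12 radical to 29, reduction of 29, and homocoupling. Fallback (known two-electron chemistry): sets out from 25 and comes back at 30. Silylation of 25 (TMSCl, imidazole, DMF) gives the tris(trimethylsilyl) ether of 25 F5. Zinc insertion (Zn dust, LiCl, THF) gives the corresponding alkylzinc iodide F6. Negishi coupling with 29 (Pd(OAc)2, SPhos, THF) gives the tris(trimethylsilyl) ether of 30 F7, and citric acid in methanol removes the silyl groups to give 30.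

**Further compounds**

F1 | step 10 | (2E,6E)-10-chloro-2,6-dimethyldeca-2,6-dien-1-ol | ClCC/C=C(\C)CC/C=C(\C)CO
F2 | step 10 | (2E,6E)-1-bromo-10-chloro-2,6-dimethyldeca-2,6-diene | ClCC/C=C(\C)CC/C=C(\C)CBr
F3 | step 11 | 8-phenylmenthyl (6E,10E)-13-chloro-2,6,10-trimethyl-3-oxo-2-(phenylselanyl)trideca-6,10-dienoate | ClCC/C=C(\C)CC/C=C(\C)CCC(=O)C(C)([Se]c1ccccc1)C(=O)O[C@H]1C[C@@H](C)CC[C@@H]1C(C)(C)c1ccccc1
F4 | step 11 | 8-phenylmenthyl (4S,5S,8S,9S,10R)-12-chloro-3-oxo-8-(phenylselanyl)-13,14,15,16-tetranorlabdan-19-oate | C[C@]1([Se]c2ccccc2)CC[C@@H]2[C@](C)(C(=O)O[C@H]3C[C@@H](C)CC[C@@H]3C(C)(C)c3ccccc3)C(=O)CC[C@@]2(C)[C@@H]1CCCl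
F5 | step 19 | tris(trimethylsilyl) ether of 25 | C=C1[C@H](O[Si](C)(C)C)C[C@@H]2[C@](C)(CO[Si](C)(C)C)[C@H](O[Si](C)(C)C)CC[C@@]2(C)[C@@H]1CCI
F6 | step 19 | alkylzinc iodide from the tris(trimethylsilyl) ether of 25 | C=C1[C@H](O[Si](C)(C)C)C[C@@H]2[C@](C)(CO[Si](C)(C)C)[C@H](O[Si](C)(C)C)CC[C@@]2(C)[C@@H]1CC[Zn]I
F7 | step 19 | tris(trimethylsilyl) ether of 30 | C=C1[C@H](O[Si](C)(C)C)C[C@@H]2[C@](C)(CO[Si](C)(C)C)[C@H](O[Si](C)(C)C)CC[C@@]2(C)[C@@H]1CCC1=CCOC1=O
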